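**Retrosynthetic overview**
1. The last skeletal cut is the aryl ketone: a C2–CH2C(O)SEt thioester is joined to a 2,5-bis(methoxymethoxy)phenylzinc reagent (Fukuyama coupling); ester cleavage, desilylation and MOM removal finish the route.
2. The strategy rests on C7 of the 2,3,4,7-tetrahydrooxepine (O1, C2 quaternary, C3, C4, C5=C6, C7): it is a lone CH2 between O1 and the trisubstituted C5=C6 alkene. It is therefore treated as the carbon of an O1=CH2+ ion, released from a methoxymethyl ether on the C2 oxygen and captured at C6 by a (Z)-vinylsilane (C6–C7 bond).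
3. C2 (R) is set before ring closure by a copper–bisoxazoline Mukaiyama aldol of a thioacetate silyl ketene acetal with an alpha-keto ester made from a homoallyl Grignard reagent and dimethyl oxalate.
4. The (Z)-vinylsilane comes from hydroalumination–iodination of 4-(trimethylsilyl)but-3-yn-1-ol and Negishi coupling with a homoprenylzinc reagent that already carries the side-chain oxygen (SeO2 oxidation of 5-bromo-2-methylpent-2-ene at the outset), so no late allylic oxidation must choose between two trisubstituted alkenes.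
5. Ring order: the arene is bought as hydroquinone; the oxepine is the only ring closed (step 10).

Key step: step 10

Remark on the chemistry: the copper–bisoxazoline aldol is assumed to show with keto ester 12 the facial sense known for pyruvate esters, so the (R,R)-ligand is specified for the 2R carbinol; the (S,S)-ligand would be used if the sense proved opposite.

**Route**

Step 1
Reactants: 1 5-bromo-2-methylpent-2-ene
Product: 2 (E)-5-bromo-2-methylpent-2-en-1-ol
Conditions: SeO2 (0.3 equiv), t-BuOOH (2 equiv), salicylic acid (0.1 equiv), CH2Cl2, 0 °C → rt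
Reagents that add atoms: selenium dioxide (O=[Se]=O); tert-butyl hydroperoxide (CC(C)(C)OO)
Why: Selenium dioxide allylic oxidation (ene reaction, then [2,3]-sigmatropic shift) attacks the methyl group trans to the chain on the more substituted alkene carbon and should give the E allylic alcohol, the primary bromide being inert and the minor over-oxidised enal being separated.

Step 2
Reactants: 2 (E)-5-bromo-2-methylpent-2-en-1-ol
Product: 3 tert-butyl{[(2E)-5-bromo-2-methylpent-2-en-1-yl]oxy}diphenylsilane
Conditions: TBDPSCl, imidazole, CH2Cl2, 0 °C → rt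
Reagents that add atoms: tert-butyl(chloro)diphenylsilane (CC(C)(C)[Si](Cl)(c1ccccc1)c1ccccc1)
Why: Standard silylation of a primary alcohol; the tert-butyldiphenylsilyl ether is chosen because it should withstand the organometallic steps, the acidic work-up of step 8 and the Lewis acid of step 10.

Step 3
Reactants: 4 4-(trimethylsilyl)but-3-yn-1-ol
Product: 6 (E)-4-iodo-4-(trimethylsilyl)but-3-en-1-ol, via vinylalane 5 (not isolated)
Conditions: i-Bu2AlH (2.5 equiv), Et2O, 0 °C → reflux; then I2, THF, −78 → 0 °C; aqueous work-up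
Reagents that add atoms: iodine (II)
Why: Hydroalumination of a 1-silylalkyne in a donor solvent is a syn addition that places aluminium on the silicon-bearing carbon (the first equivalent of hydride is consumed by the hydroxyl), and iodinolysis of the C–Al bond with retention should give the alpha-iodovinylsilane with silicon cis to the hydroxyethyl chain.

Step 4
Reactants: 3 tert-butyl{[(2E)-5-bromo-2-methylpent-2-en-1-yl]oxy}diphenylsilane; 6 (E)-4-iodo-4-(trimethylsilyl)but-3-en-1-ol
Product: 8 (3Z,7E)-9-(tert-butyldiphenylsilyloxy)-8-methyl-4-(trimethylsilyl)nona-3,7-dien-1-ol, via alkylzinc bromide 7 (not isolated)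
Conditions: 3, Zn dust (activated), LiCl, THF, 50 °C; then slow addition to 6, Pd(OAc)2 (2 mol%), SPhos (4 mol%), THF, 25 °C
Reagents that add atoms: none
Why: Negishi coupling: LiCl-assisted zinc insertion into the primary bromide, then sp2–sp3 coupling at the alkenyl iodide with retention of geometry, the bulky biarylphosphine making coupling at the hindered silicon-bearing carbon faster than beta-hydride elimination or protonolysis of the zinc reagent by the free hydroxyl.

Step 5
Reactants: 8 (3Z,7E)-9-(tert-butyldiphenylsilyloxy)-8-methyl-4-(trimethylsilyl)nona-3,7-dien-1-ol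
Product: 9 tert-butyl{[(2E,6Z)-9-bromo-2-methyl-6-(trimethylsilyl)nona-2,6-dien-1-yl]oxy}diphenylsilane
Conditions: CBr4, PPh3, 2,6-lutidine, CH2Cl2, 0 °C
Reagents that add atoms: carbon tetrabromide (BrC(Br)(Br)Br)
Why: Appel bromination of a primary alcohol under buffered conditions, which should leave the acid-sensitive vinylsilane and the silyl ether untouched.

Step 6
Reactants: 9 tert-butyl{[(2E,6Z)-9-bromo-2-methyl-6-(trimethylsilyl)nona-2,6-dien-1-yl]oxy}diphenylsilane; 10 dimethyl oxalate
Product: 12 methyl (5Z,9E)-11-(tert-butyldiphenylsilyloxy)-10-methyl-2-oxo-6-(trimethylsilyl)undeca-5,9-dienoate, via Grignard reagent 11 (not isolated)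
Conditions: Mg, THF, 0 °C → rt; then added to 10 (3 equiv), THF–Et2O, −78 °C; aq NH4Cl
Reagents that add atoms: none
Why: Grignard acylation of excess dimethyl oxalate by inverse addition at −78 °C should stop at the alpha-keto ester because the tetrahedral magnesium adduct persists until work-up, and the reagent is made and used cold so that homoallyl–cyclopropylcarbinyl equilibration cannot erode the vinylsilane geometry.

Step 7
Reactants: 13 S-ethyl thioacetate
Product: 15 1-(ethylsulfanyl)-1-(trimethylsilyloxy)ethene, via lithium enolate 14 (not isolated)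
Conditions: LDA (i-Pr2NLi), Me3SiCl, THF, −78 °C
Reagents that add atoms: chlorotrimethylsilane (C[Si](C)(C)Cl)
Why: Kinetic enolisation of the thioester and O-silylation of the enolate give the silyl ketene thioacetal (standard enol silane formation).

Step 8
Reactants: 12 methyl (5Z,9E)-11-(tert-butyldiphenylsilyloxy)-10-methyl-2-oxo-6-(trimethylsilyl)undeca-5,9-dienoate; 15 1-(ethylsulfanyl)-1-(trimethylsilyloxy)ethene
Product: 17 methyl (2R,5Z,9E)-11-(tert-butyldiphenylsilyloxy)-2-[2-(ethylsulfanyl)-2-oxoethyl]-2-hydroxy-10-methyl-6-(trimethylsilyl)undeca-5,9-dienoate, via silyl ether 16 (not isolated)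
Conditions: Cu(OTf)2 (10 mol%), (R,R)-t-Bu-box [2,2'-(propane-2,2-diyl)bis((4R)-4-tert-butyl-4,5-dihydrooxazole)] (11 mol%), THF, −78 °C; then 1 M aq HCl, THF, rt
Reagents that add atoms: none
Why: Catalytic enantioselective Mukaiyama aldol addition in which the alpha-keto ester chelates the C2-symmetric divalent-copper bisoxazoline complex through both carbonyl groups, the tert-butyl groups leave one ketone face open, and with the (R,R)-ligand the nucleophile should add to the re face and set C2 as R, after which dilute acid cleaves the O-trimethylsilyl ether.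

Step 9
Reactants: 17 methyl (2R,5Z,9E)-11-(tert-butyldiphenylsilyloxy)-2-[2-(ethylsulfanyl)-2-oxoethyl]-2-hydroxy-10-methyl-6-(trimethylsilyl)undeca-5,9-dienoate
Product: 18 methyl (2R,5Z,9E)-11-(tert-butyldiphenylsilyloxy)-2-[2-(ethylsulfanyl)-2-oxoethyl]-2-(methoxymethoxy)-10-methyl-6-(trimethylsilyl)undeca-5,9-dienoate
Conditions: MOMCl, i-Pr2NEt, Bu4NI (cat.), ClCH2CH2Cl, 50 °C
Reagents that add atoms: chloromethyl methyl ether (COCCl)
Why: O-alkylation of the neutral tertiary hydroxyl by the highly electrophilic, iodide-activated chloromethyl ether with a hindered amine as acid scavenger, so that no alkoxide is formed and retro-aldol cleavage should be avoided.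

Step 10
Reactants: 18 methyl (2R,5Z,9E)-11-(tert-butyldiphenylsilyloxy)-2-[2-(ethylsulfanyl)-2-oxoethyl]-2-(methoxymethoxy)-10-methyl-6-(trimethylsilyl)undeca-5,9-dienoate
Product: 19 methyl (2R)-6-[(3E)-5-(tert-butyldiphenylsilyloxy)-4-methylpent-3-en-1-yl]-2-[2-(ethylsulfanyl)-2-oxoethyl]-2,3,4,7-tetrahydrooxepine-2-carboxylate
Conditions: Me3SiOTf (0.5 equiv), 2,6-di-tert-butyl-4-methylpyridine (0.5 equiv), CH2Cl2 (0.01 M), −78 → −20 °C; Et3N, aq NaHCO3 quench
Reagents that add atoms: none
Why: The silyl triflate silylates the less hindered, more basic methoxy oxygen of the acetal and MeOSiMe3 departs, leaving the O1=C7H2 oxocarbenium ion, which the ester on C2 makes strongly electrophilic; C6 of the vinylsilane attacks C7, positive charge develops on C5 beta to silicon, and loss of the silyl group to triflate regenerates the promoter and leaves the C5=C6 alkene. The closest known reaction type is the acetal-initiated, vinylsilane-terminated (silyl-Prins) cyclisation of alkoxymethyl ethers of (Z)-5-silylpent-4-en-1-ols to 2,3,4,7-tetrahydrooxepines. The oxepine closes in a 7-endo-trig mode with respect to the C5=C6 alkene. No stereocentre is formed and C2 is not touched, while the alkene geometry is transferred with retention, so that silicon cis to C4 becomes C7 cis to C4 as the ring requires. The step needs site selectivity for C6 over C5 (which would give a six-membered ring and an alpha-silyl cation) and this rests on the beta-silicon effect; the side-chain alkene is deactivated by its allylic silyloxy group and could only close a ring of ten atoms, and the non-nucleophilic triflate counter-ion together with the hindered pyridine should disfavour dealkylative capture of the cation by the ester carbonyl and protodesilylation.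

Step 11
Reactants: 20 hydroquinone
Product: 21 1,4-bis(methoxymethoxy)benzene
Conditions: MOMCl, i-Pr2NEt, CH2Cl2, 0 °C → rt
Reagents that add atoms: chloromethyl methyl ether (COCCl)
Why: Double O-alkylation of the phenol with chloromethyl methyl ether, which installs groups that direct the ortho-metalation of step 12 and fall under mild acid at the end.

Step 12
Reactants: 19 methyl (2R)-6-[(3E)-5-(tert-butyldiphenylsilyloxy)-4-methylpent-3-en-1-yl]-2-[2-(ethylsulfanyl)-2-oxoethyl]-2,3,4,7-tetrahydrooxepine-2-carboxylate; 21 1,4-bis(methoxymethoxy)benzene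
Product: 24 methyl (2R)-2-{2-[2,5-bis(methoxymethoxy)phenyl]-2-oxoethyl}-6-[(3E)-5-(tert-butyldiphenylsilyloxy)-4-methylpent-3-en-1-yl]-2,3,4,7-tetrahydrooxepine-2-carboxylate, via aryllithium 22 (not isolated), via arylzinc chloride 23 (not isolated)
Conditions: 21, n-BuLi, THF, 0 °C → rt; ZnCl2, 0 °C → rt; then 19, PdCl2(PPh3)2 (10 mol%), THF–toluene, 40 °C; aq NH4Cl
Reagents that add atoms: none
Why: Fukuyama coupling: MOM-directed ortho-lithiation and transmetalation to zinc give a mild arylzinc reagent, and zerovalent palladium (formed in situ from the precatalyst) inserts into the C–S bond of the thioester and should deliver the aryl ketone without touching the methyl ester, the silyl ether or the alkenes.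

Step 13
Reactants: 24 methyl (2R)-2-{2-[2,5-bis(methoxymethoxy)phenyl]-2-oxoethyl}-6-[(3E)-5-(tert-butyldiphenylsilyloxy)-4-methylpent-3-en-1-yl]-2,3,4,7-tetrahydrooxepine-2-carboxylate
Product: 26 (2R)-2-{2-[2,5-bis(methoxymethoxy)phenyl]-2-oxoethyl}-6-[(3E)-5-(tert-butyldiphenylsilyloxy)-4-methylpent-3-en-1-yl]-2,3,4,7-tetrahydrooxepine-2-carboxylic acid, via stannyl ester 25 (not isolated)
Conditions: Me3SnOH (6 equiv), ClCH2CH2Cl, 80 °C; then 0.1 M aq HCl wash
Reagents that add atoms: trimethyltin hydroxide (C[Sn](C)(C)O)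
Why: Methyl ester cleavage with trimethyltin hydroxide, a nearly neutral reagent that should attack the alpha-alkoxy-activated ester while sparing the beta-alkoxy ketone (prone to E1cB ring opening under stronger base), the MOM ethers and the silyl ether, the dilute acid wash freeing the acid from its stannyl ester.

Step 14
Reactants: 26 (2R)-2-{2-[2,5-bis(methoxymethoxy)phenyl]-2-oxoethyl}-6-[(3E)-5-(tert-butyldiphenylsilyloxy)-4-methylpent-3-en-1-yl]-2,3,4,7-tetrahydrooxepine-2-carboxylic acid
Product: 27 (2R)-2-{2-[2,5-bis(methoxymethoxy)phenyl]-2-oxoethyl}-6-[(3E)-5-hydroxy-4-methylpent-3-en-1-yl]-2,3,4,7-tetrahydrooxepine-2-carboxylic acid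
Conditions: HF·pyridine, pyridine, THF, 0 °C → rt
Reagents that add atoms: none
Why: Fluoride-mediated desilylation (driven by Si–F bond formation) under buffered, non-basic conditions should free the allylic alcohol without touching the aryl MOM ethers or the base-sensitive beta-alkoxy ketone.

Step 15
Reactants: 27 (2R)-2-{2-[2,5-bis(methoxymethoxy)phenyl]-2-oxoethyl}-6-[(3E)-5-hydroxy-4-methylpent-3-en-1-yl]-2,3,4,7-tetrahydrooxepine-2-carboxylic acid
Product: 28 (2R)-2-[2-(2,5-dihydroxyphenyl)-2-oxoethyl]-6-[(3E)-5-hydroxy-4-methylpent-3-en-1-yl]-2,3,4,7-tetrahydrooxepine-2-carboxylic acid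
Conditions: 2 M aq HCl–THF (1:2), degassed, argon, 35 °C
Reagents that add atoms: none
Why: Acid-catalysed hydrolysis of the two aryl methoxymethyl acetals in an alcohol-free, degassed medium, so that the carboxylic acid is not esterified and the hydroquinone is not oxidised, while C2 carries no hydrogen and cannot epimerise.

**Compound list**
1 | 5-bromo-2-methylpent-2-ene | CC(C)=CCCBr | starting material
2 | (E)-5-bromo-2-methylpent-2-en-1-ol | C/C(CO)=C\CCBr | intermediate
3 | tert-butyl{[(2E)-5-bromo-2-methylpent-2-en-1-yl]oxy}diphenylsilane | C/C(CO[Si](c1ccccc1)(c1ccccc1)C(C)(C)C)=C\CCBr | intermediate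
4 | 4-(trimethylsilyl)but-3-yn-1-ol | C[Si](C)(C)C#CCCO | starting material
5 | diisobutylaluminium alkoxide of (Z)-4-(diisobutylalumanyl)-4-(trimethylsilyl)but-3-en-1-ol (vinylalane) | CC(C)C[Al](CC(C)C)OCC/C=C(/[Al](CC(C)C)CC(C)C)[Si](C)(C)C | intermediate (not isolated)
6 | (E)-4-iodo-4-(trimethylsilyl)but-3-en-1-ol | OCC/C=C(/I)[Si](C)(C)C | intermediate
7 | [(3E)-5-(tert-butyldiphenylsilyloxy)-4-methylpent-3-en-1-yl]zinc bromide | C/C(CO[Si](c1ccccc1)(c1ccccc1)C(C)(C)C)=C\CC[Zn]Br | intermediate (not isolated)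
8 | (3Z,7E)-9-(tert-butyldiphenylsilyloxy)-8-methyl-4-(trimethylsilyl)nona-3,7-dien-1-ol | C/C(CO[Si](c1ccccc1)(c1ccccc1)C(C)(C)C)=C\CC/C(=C/CCO)[Si](C)(C)C | intermediate
9 | tert-butyl{[(2E,6Z)-9-bromo-2-methyl-6-(trimethylsilyl)nona-2,6-dien-1-yl]oxy}diphenylsilane | C/C(CO[Si](c1ccccc1)(c1ccccc1)C(C)(C)C)=C\CC/C(=C/CCBr)[Si](C)(C)C | intermediate
10 | dimethyl oxalate | COC(=O)C(=O)OC | starting material
11 | [(3Z,7E)-9-(tert-butyldiphenylsilyloxy)-8-methyl-4-(trimethylsilyl)nona-3,7-dien-1-yl]magnesium bromide | C/C(CO[Si](c1ccccc1)(c1ccccc1)C(C)(C)C)=C\CC/C(=C/CC[Mg]Br)[Si](C)(C)C | intermediate (not isolated)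
12 | methyl (5Z,9E)-11-(tert-butyldiphenylsilyloxy)-10-methyl-2-oxo-6-(trimethylsilyl)undeca-5,9-dienoate | C/C(CO[Si](c1ccccc1)(c1ccccc1)C(C)(C)C)=C\CC/C(=C/CCC(=O)C(=O)OC)[Si](C)(C)C | intermediate
13 | S-ethyl thioacetate | CC(=O)SCC | starting material
14 | lithium enolate of S-ethyl thioacetate | [Li]OC(=C)SCC | intermediate (not isolated)
15 | 1-(ethylsulfanyl)-1-(trimethylsilyloxy)ethene | C=C(O[Si](C)(C)C)SCC | intermediate
16 | methyl (2R,5Z,9E)-11-(tert-butyldiphenylsilyloxy)-2-[2-(ethylsulfanyl)-2-oxoethyl]-10-methyl-6-(trimethylsilyl)-2-(trimethylsilyloxy)undeca-5,9-dienoate | C/C(CO[Si](c1ccccc1)(c1ccccc1)C(C)(C)C)=C\CC/C(=C/CC[C@@](CC(=O)SCC)(C(=O)OC)O[Si](C)(C)C)[Si](C)(C)C | intermediate (not isolated)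
17 | methyl (2R,5Z,9E)-11-(tert-butyldiphenylsilyloxy)-2-[2-(ethylsulfanyl)-2-oxoethyl]-2-hydroxy-10-methyl-6-(trimethylsilyl)undeca-5,9-dienoate | C/C(CO[Si](c1ccccc1)(c1ccccc1)C(C)(C)C)=C\CC/C(=C/CC[C@@](CC(=O)SCC)(C(=O)OC)O)[Si](C)(C)C | intermediate
18 | methyl (2R,5Z,9E)-11-(tert-butyldiphenylsilyloxy)-2-[2-(ethylsulfanyl)-2-oxoethyl]-2-(methoxymethoxy)-10-methyl-6-(trimethylsilyl)undeca-5,9-dienoate | C/C(CO[Si](c1ccccc1)(c1ccccc1)C(C)(C)C)=C\CC/C(=C/CC[C@@](CC(=O)SCC)(C(=O)OC)OCOC)[Si](C)(C)C | intermediate (key-step precursor)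
19 | methyl (2R)-6-[(3E)-5-(tert-butyldiphenylsilyloxy)-4-methylpent-3-en-1-yl]-2-[2-(ethylsulfanyl)-2-oxoethyl]-2,3,4,7-tetrahydrooxepine-2-carboxylate | C/C(CO[Si](c1ccccc1)(c1ccccc1)C(C)(C)C)=C\CCC1=CCC[C@@](CC(=O)SCC)(C(=O)OC)OC1 | intermediate (key-step product)
20 | hydroquinone | Oc1ccc(O)cc1 | starting material
21 | 1,4-bis(methoxymethoxy)benzene | COCOc1ccc(OCOC)cc1 | intermediate
22 | [2,5-bis(methoxymethoxy)phenyl]lithium | [Li]c1cc(OCOC)ccc1OCOC | intermediate (not isolated)
23 | [2,5-bis(methoxymethoxy)phenyl]zinc chloride | Cl[Zn]c1cc(OCOC)ccc1OCOC | intermediate (not isolated)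
24 | methyl (2R)-2-{2-[2,5-bis(methoxymethoxy)phenyl]-2-oxoethyl}-6-[(3E)-5-(tert-butyldiphenylsilyloxy)-4-methylpent-3-en-1-yl]-2,3,4,7-tetrahydrooxepine-2-carboxylate | C/C(CO[Si](c1ccccc1)(c1ccccc1)C(C)(C)C)=C\CCC1=CCC[C@@](CC(=O)c2cc(OCOC)ccc2OCOC)(C(=O)OC)OC1 | intermediate
25 | trimethylstannyl ester of acid 26 | C/C(CO[Si](c1ccccc1)(c1ccccc1)C(C)(C)C)=C\CCC1=CCC[C@@](CC(=O)c2cc(OCOC)ccc2OCOC)(C(=O)O[Sn](C)(C)C)OC1 | intermediate (not isolated)
26 | (2R)-2-{2-[2,5-bis(methoxymethoxy)phenyl]-2-oxoethyl}-6-[(3E)-5-(tert-butyldiphenylsilyloxy)-4-methylpent-3-en-1-yl]-2,3,4,7-tetrahydrooxepine-2-carboxylic acid | C/C(CO[Si](c1ccccc1)(c1ccccc1)C(C)(C)C)=C\CCC1=CCC[C@@](CC(=O)c2cc(OCOC)ccc2OCOC)(C(=O)O)OC1 | intermediate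
27 | (2R)-2-{2-[2,5-bis(methoxymethoxy)phenyl]-2-oxoethyl}-6-[(3E)-5-hydroxy-4-methylpent-3-en-1-yl]-2,3,4,7-tetrahydrooxepine-2-carboxylic acid | C/C(CO)=C\CCC1=CCC[C@@](CC(=O)c2cc(OCOC)ccc2OCOC)(C(=O)O)OC1 | intermediate
28 | (2R)-2-[2-(2,5-dihydroxyphenyl)-2-oxoethyl]-6-[(3E)-5-hydroxy-4-methylpent-3-en-1-yl]-2,3,4,7-tetrahydrooxepine-2-carboxylic acid (CNP0570804.1) | C/C(CO)=C\CCC1=CCC[C@@](CC(=O)c2cc(O)ccc2O)(C(=O)O)OC1 | target

**Step count**
Total: 15 steps. Longest linear sequence: 12 steps, from 1 to 28 through steps 1, 2, 4, 5, 6, 8, 9, 10, 12, 13, 14 and 15.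

**Steps most likely to fail**

Step 10 (oxepine closure). What may go wrong:
- the acetal may ionise in the wrong sense, with loss of the formaldehyde unit from O1;
- the oxocarbenium ion may be captured by the neighbouring ester carbonyl and then dealkylated;
- the vinylsilane may be protodesilylated;
- the seven-membered closure may be too slow to outrun intermolecular reaction.

Fallback (ring-closing metathesis that forms C5=C6 in place of C6–C7), setting out from dimethyl oxalate 10 and returning at oxepine 19. But-3-enylmagnesium bromide acylates 10 (THF, −78 °C) to methyl 2-oxohex-5-enoate F1. The copper–bisoxazoline aldol of step 8 with 15 then gives, through the silyl ether methyl (2R)-2-[2-(ethylsulfanyl)-2-oxoethyl]-2-(trimethylsilyloxy)hex-5-enoate F2, the carbinol methyl (2R)-2-[2-(ethylsulfanyl)-2-oxoethyl]-2-hydroxyhex-5-enoate F3. Separately, bromide 3 is converted with Mg into [(3E)-5-(tert-butyldiphenylsilyloxy)-4-methylpent-3-en-1-yl]magnesium bromide F4, which adds to propargyl alcohol under CuI catalysis to give (E)-7-(tert-butyldiphenylsilyloxy)-6-methyl-2-methylidenehept-5-en-1-ol F5. Cl3CCN and DBU convert this into (E)-7-(tert-butyldiphenylsilyloxy)-6-methyl-2-methylidenehept-5-en-1-yl 2,2,2-trichloroacetimidate F6. TfOH-catalysed O-allylation of F3 with F6, in which no alkoxide is formed, gives methyl (2R)-2-{[(E)-7-(tert-butyldiphenylsilyloxy)-6-methyl-2-methylidenehept-5-en-1-yl]oxy}-2-[2-(ethylsulfanyl)-2-oxoethyl]hex-5-enoate F7. The second-generation Hoveyda–Grubbs catalyst (CH2Cl2, 40 °C) then closes the ring to 19 with loss of ethene.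

Step 9 (methoxymethylation of the tertiary aldol). What may go wrong: retro-aldol fragmentation or E1cB loss of the tertiary oxygen under the amine base at 50 °C, or incomplete alkylation of the hindered hydroxyl.

Fallback, from carbinol 17 back to acetal 18: acid-catalysed acetal exchange with dimethoxymethane (P2O5, CHCl3, 0 °C → rt). This transfers the methoxymethyl group to the neutral alcohol through the MeO–CH2+ ion and never forms the alkoxide. It passes through no new compound (F0).

Step 12 (aryl ketone formation). What may go wrong: slow transmetalation of the ortho-substituted arylzinc reagent to the acylpalladium intermediate, so that homocoupling, protodezincation or ring opening by beta-elimination compete.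

Fallback, from aryllithium 22 and thioester 19 back to ketone 24: 22 is quenched with B(Oi-Pr)3 and hydrolysed to 2,5-bis(methoxymethoxy)phenylboronic acid F8. This is coupled with 19 under base-free Liebeskind–Srogl conditions (Pd2(dba)3, tri(2-furyl)phosphine, copper thiophene-2-carboxylate Cu(O2CC4H3S) with monovalent copper, THF, 50 °C).

**Further compounds**
F1 | step 10 | methyl 2-oxohex-5-enoate | C=CCCC(=O)C(=O)OC
F2 | step 10 | methyl (2R)-2-[2-(ethylsulfanyl)-2-oxoethyl]-2-(trimethylsilyloxy)hex-5-enoate | C=CCC[C@@](CC(=O)SCC)(C(=O)OC)O[Si](C)(C)C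
F3 | step 10 | methyl (2R)-2-[2-(ethylsulfanyl)-2-oxoethyl]-2-hydroxyhex-5-enoate | C=CCC[C@@](CC(=O)SCC)(C(=O)OC)O
F4 | step 10 | [(3E)-5-(tert-butyldiphenylsilyloxy)-4-methylpent-3-en-1-yl]magnesium bromide | C/C(CO[Si](c1ccccc1)(c1ccccc1)C(C)(C)C)=C\CC[Mg]Br
F5 | step 10 | (E)-7-(tert-butyldiphenylsilyloxy)-6-methyl-2-methylidenehept-5-en-1-ol | C/C(CO[Si](c1ccccc1)(c1ccccc1)C(C)(C)C)=C\CCC(=C)CO
F6 | step 10 | (E)-7-(tert-butyldiphenylsilyloxy)-6-methyl-2-methylidenehept-5-en-1-yl 2,2,2-trichloroacetimidate | C/C(CO[Si](c1ccccc1)(c1ccccc1)C(C)(C)C)=C\CCC(=C)COC(=N)C(Cl)(Cl)Cl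
F7 | step 10 | methyl (2R)-2-{[(E)-7-(tert-butyldiphenylsilyloxy)-6-methyl-2-methylidenehept-5-en-1-yl]oxy}-2-[2-(ethylsulfanyl)-2-oxoethyl]hex-5-enoate | C=CCC[C@@](CC(=O)SCC)(C(=O)OC)OCC(=C)CC/C=C(\C)CO[Si](c1ccccc1)(c1ccccc1)C(C)(C)C
F0 | step 9 | none | none
F8 | step 12 | 2,5-bis(methoxymethoxy)phenylboronic acid | COCOc1ccc(OCOC)c(B(O)O)c1
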